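**Retrosynthetic overview**
1. B-ring C–O bond: the 3'-OH is not bought in; it is put onto C5 of arylacetic acid 1 by C–H oxygenation (aryl benzoate 2, then phenol acid 3). C5 is the only free site ortho/para to the methoxy group.
2. C ring: 3 and phloroglucinol 4 give deoxybenzoin 5, DMF supplies C2 (enaminone 6), and O1–C2 closure gives bromo-isoflavone 7. This pyranone is the only ring formed; the A and B rings are bought.
3. Side chain: enyne 8 and pinacolborane 9 give (E)-dienylboronate 10; Suzuki coupling of 7 with 10 forms the C5'–C bond and gives target 11. It is done last because the diene is acid-sensitive.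
4. No protecting groups are used; the E geometry comes from syn-hydroboration.

Assumption: the target has no stereocentre, so "single enantiomer" is read as the single (E)-alkene isomer drawn.

**Step 1**
Reactants: 1 2-(3-bromo-4-methoxyphenyl)acetic acid
Product: 3 2-(3-bromo-5-hydroxy-4-methoxyphenyl)acetic acid, via aryl benzoate 2 (not isolated)
Conditions: (BzO)2 (1.3 equiv), TfOH (10 mol%), HFIP, 0 → 25 °C; then 2 M NaOH, THF, 25 °C; HCl work-up
Reagents that add atoms: dibenzoyl peroxide, O=C(OOC(=O)c1ccccc1)c1ccccc1
Why: Proposed new method: Brønsted-acid-catalysed electrophilic aromatic C–H benzoyloxylation in HFIP, in which TfOH/HFIP hydrogen bonding polarises the weak O–O bond of dibenzoyl peroxide so that C5 of 1 (the only free position ortho/para to OMe, since the para carbon and the other ortho carbon are substituted) attacks a peroxide oxygen in an SEAr step with benzoic acid as leaving group; ester 2 is less electron-rich than 1, so it is not oxidised further and is saponified in the same flask; the closest known reaction types are arene C–H hydroxylation with cyclic diacyl peroxides or bis(sulfonyl) peroxides in fluorinated alcohols and the stoichiometric Lewis-acid-promoted benzoyloxylation of anisoles with diacyl peroxides.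

**Step 2**
Reactants: 3 2-(3-bromo-5-hydroxy-4-methoxyphenyl)acetic acid; 4 benzene-1,3,5-triol (phloroglucinol, anhydrous)
Product: 7 3-(3-bromo-5-hydroxy-4-methoxyphenyl)-5,7-dihydroxy-4H-chromen-4-one, via deoxybenzoin 5 (not isolated), via enaminone 6 (not isolated)
Conditions: 4 (1.0 equiv), BF3·OEt2 (solvent), 85 °C; then DMF, MsCl (3 equiv), 70 °C; H2O work-up
Reagents that add atoms: N,N-dimethylformamide, CN(C)C=O
Why: One-pot Friedel–Crafts C-acylation of symmetric phloroglucinol, then Vilsmeier-type formylation of the boron-chelated deoxybenzoin and ring closure by addition–elimination of the ortho-OH at the enaminone carbon (O1–C2 bond); this is the established one-pot isoflavone synthesis and tolerates free phenols, the aryl methyl ether and the aryl bromide.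

**Step 3**
Reactants: 8 2-methylbut-1-en-3-yne; 9 4,4,5,5-tetramethyl-1,3,2-dioxaborolane (pinacolborane)
Product: 10 (E)-4,4,5,5-tetramethyl-2-(3-methylbuta-1,3-dien-1-yl)-1,3,2-dioxaborolane
Conditions: Cp2Zr(H)Cl (5 mol%), 8 (1.2 equiv), CH2Cl2, 25 °C
Reagents that add atoms: none
Why: Zirconocene-catalysed syn-hydroboration of the terminal alkyne (it reacts in preference to the 1,1-disubstituted alkene) puts boron on the terminal carbon and fixes the E geometry of the new double bond.

**Step 4**
Reactants: 7 3-(3-bromo-5-hydroxy-4-methoxyphenyl)-5,7-dihydroxy-4H-chromen-4-one; 10 (E)-4,4,5,5-tetramethyl-2-(3-methylbuta-1,3-dien-1-yl)-1,3,2-dioxaborolane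
Product: 11 5,7-dihydroxy-3-{3-hydroxy-4-methoxy-5-[(1E)-3-methylbuta-1,3-dien-1-yl]phenyl}-4H-chromen-4-one
Conditions: 10 (1.5 equiv), SPhos Pd G3 (3 mol%), K3PO4 (5 equiv), 1,4-dioxane/H2O 4:1, degassed, 80 °C; work-up at pH 5
Reagents that add atoms: none
Why: Suzuki–Miyaura coupling of the aryl bromide with the alkenylboronate goes with retention of the E geometry; a dialkylbiarylphosphine catalyst handles the electron-rich ortho-substituted bromide and aqueous phosphate tolerates the three free phenols.

**Compound list**
1 | 2-(3-bromo-4-methoxyphenyl)acetic acid | COc1ccc(CC(=O)O)cc1Br | starting material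
2 | 2-[3-(benzoyloxy)-5-bromo-4-methoxyphenyl]acetic acid | COc1c(Br)cc(CC(=O)O)cc1OC(=O)c1ccccc1 | intermediate
3 | 2-(3-bromo-5-hydroxy-4-methoxyphenyl)acetic acid | COc1c(O)cc(CC(=O)O)cc1Br | intermediate
4 | benzene-1,3,5-triol (phloroglucinol) | Oc1cc(O)cc(O)c1 | starting material
5 | 2-(3-bromo-5-hydroxy-4-methoxyphenyl)-1-(2,4,6-trihydroxyphenyl)ethan-1-one (held as its BF2 chelate in the flask) | COc1c(O)cc(CC(=O)c2c(O)cc(O)cc2O)cc1Br | intermediate
6 | 2-(3-bromo-5-hydroxy-4-methoxyphenyl)-3-(dimethylamino)-1-(2,4,6-trihydroxyphenyl)prop-2-en-1-one (alkene geometry undefined) | COc1c(O)cc(C(=CN(C)C)C(=O)c2c(O)cc(O)cc2O)cc1Br | intermediate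
7 | 3-(3-bromo-5-hydroxy-4-methoxyphenyl)-5,7-dihydroxy-4H-chromen-4-one | COc1c(O)cc(-c2coc3cc(O)cc(O)c3c2=O)cc1Br | intermediate
8 | 2-methylbut-1-en-3-yne | C=C(C)C#C | starting material
9 | 4,4,5,5-tetramethyl-1,3,2-dioxaborolane (pinacolborane) | CC1(C)OBOC1(C)C | starting material
10 | (E)-4,4,5,5-tetramethyl-2-(3-methylbuta-1,3-dien-1-yl)-1,3,2-dioxaborolane | C=C(C)/C=C/B1OC(C)(C)C(C)(C)O1 | intermediate
11 | 5,7-dihydroxy-3-{3-hydroxy-4-methoxy-5-[(1E)-3-methylbuta-1,3-dien-1-yl]phenyl}-4H-chromen-4-one | C=C(C)/C=C/c1cc(-c2coc3cc(O)cc(O)c3c2=O)cc(O)c1OC | target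

**Step count and risks**
Total step count: 4. Longest linear sequence: 3 (steps 1, 2 and 4; step 3 is the side branch).

Steps most likely to fail:

Step 1 (the proposed new method). The risks are slow attack at C5, which is flanked by the methoxy group, and acid-induced decomposition of the peroxide before it reacts. The fallback uses known chemistry, sets out from 1 and comes back at 3. Electrophilic iodination at the same position (NIS, cat. TfOH, MeCN, 25 °C) gives 2-(3-bromo-5-iodo-4-methoxyphenyl)acetic acid F1. Copper-catalysed Ullmann-type hydroxylation of the C–I bond (CuI, 1,10-phenanthroline, KOH, DMSO/H2O, 100 °C) then gives 3; the less reactive, electron-rich C–Br bond should stay intact under these conditions.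

Step 4. The risks are sluggish oxidative addition of the electron-rich bromide in the presence of three phenoxides, and loss of the dienylboronate by protodeboronation or polymerisation. The fallback sets out from 7 and comes back at 11. A Heck reaction with 2-methylbut-3-en-2-ol (Pd(OAc)2, P(o-tol)3, Et3N, DMF, 100 °C) gives 3-[3-hydroxy-5-[(E)-3-hydroxy-3-methylbut-1-en-1-yl]-4-methoxyphenyl]-5,7-dihydroxy-4H-chromen-4-one F2. Acid-catalysed dehydration of this tertiary allylic alcohol (cat. TsOH·H2O, 1,4-dioxane, 70 °C) can only eliminate toward a methyl group and gives 11.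

Step 2. The risk is in the second stage of the one-pot sequence, where the extra B-ring phenol could be formylated or mesylated. The fallback sets out from 3 and 4 and comes back at 7, replacing the one-pot boron-chelate/Vilsmeier sequence with two separate stages. Only the BF3·OEt2 acylation is run, and deoxybenzoin 5 is isolated after aqueous work-up. The free ketone is then aminomethylenated with N,N-dimethylformamide dimethyl acetal (THF, 65 °C) to 6, which closes spontaneously to 7. This fallback makes no compound outside the list (F0).

**Further compounds**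
F1 | step 1 | 2-(3-bromo-5-iodo-4-methoxyphenyl)acetic acid | COc1c(I)cc(CC(=O)O)cc1Br
F0 | step 2 | none | none
F2 | step 4 | 3-[3-hydroxy-5-[(E)-3-hydroxy-3-methylbut-1-en-1-yl]-4-methoxyphenyl]-5,7-dihydroxy-4H-chromen-4-one | COc1c(O)cc(-c2coc3cc(O)cc(O)c3c2=O)cc1/C=C/C(C)(C)O
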